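**Plan**
1. Retrosynthetic cuts: the acetate C–O bond; the bond between the alkene carbon C(=CH2) and the CH(CH2OAc) carbon (gives enol triflate 15 and secondary iodide 29); both C4–CH3 bonds of the hydrindane (gives C4 ketone 5); in the lactone part, the ring C4–CH2 bond (allylation of a malate) and the lactone C5–O bond.
2. Enabling feature: in the six-membered ring of the trans-hydrindane, the gem-dimethyl carbon C4 lies next to the ring-fusion carbon C3a–H. C7a (angular CH3), C3a (H) and C1 (side chain cis to that CH3) are C13, C14 and C17 of vitamin D2. Ozonolysis of the vitamin leaves a ketone exactly at C4 (steroid C8), and steroid C20 and C21 become the C=CH2 unit.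
3. Forward, hydrindane: both carbocycles come intact from vitamin D2; C4=O becomes C4(CH3)2 with Me2TiCl2; the side chain is then cut back to the methyl ketone and converted into the terminal enol triflate.
4. Forward, lactone: dimethyl (R)-malate is allylated; the butyrolactone (ring A) closes after reduction of the distal carboxyl group; the cis hydroxyl group then closes a temporary cyclic acetal (ring B) on the ozonolysed allyl chain.
5. Union and end: a nickel-catalysed reductive coupling joins 15 to the ring B iodide; ring B is opened by hydrolysis and reduction, and the primary alcohol is acetylated.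
6. Stereochemistry: C1, C3a and C7a come from vitamin D2. The carbinol centre comes from (R)-malate. The lactone C4 centre is set by anti-selective Fráter–Seebach alkylation (anti in the chain equals cis in the ring). The CH(CH2OAc) centre is set by coupling on the convex face of the cis-fused A/B bicycle.

Key step: step 4

Remark: the hemiacetal-type carbons of 26, 27 and 31 are expected as anomeric mixtures and are written without a descriptor; they end as an sp2 carbon or a CH2 group. Hydrindane locants follow octahydro-1H-indene. The bicycle is numbered as furo[2,3-c]furan (O1, C2 acetal carbon, C3, C3a, C4, O5, C6 carbonyl, C6a).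

Step 1
Reactants: 1 vitamin D2 (ergocalciferol)
Product: 3 CD-ring diol (1R,3aR,4S,7aR)-1-[(2S)-1-hydroxypropan-2-yl]-7a-methyloctahydro-1H-inden-4-ol, via keto aldehyde 2 (not isolated)
Conditions: O3, CH2Cl2–MeOH, pyridine (1%), −78 °C; then NaBH4, −78 °C → rt
Reagents that add atoms: ozone, [O-][O+]=O
Why: Exhaustive ozonolysis with reductive work-up cuts the C7=C8 and C22=C23 double bonds, and borohydride should reach the ring ketone of 2 from the face opposite the angular methyl group, giving the axial alcohol whose configuration is erased again in step 3.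

Step 2
Reactants: 3 CD-ring diol
Product: 4 primary silyl ether (1R,3aR,4S,7aR)-1-[(2S)-1-{[tert-butyl(diphenyl)silyl]oxy}propan-2-yl]-7a-methyloctahydro-1H-inden-4-ol
Conditions: t-BuPh2SiCl (1.05 equiv), imidazole, DMF, 0 °C → rt
Reagents that add atoms: tert-butyl(chloro)diphenylsilane, CC(C)(C)[Si](Cl)(c1ccccc1)c1ccccc1
Why: Silyl ether formation under steric control, in which the bulky chlorosilane takes the open primary hydroxyl group and leaves the axial secondary one beside the ring fusion untouched.

Step 3
Reactants: 4 primary silyl ether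
Product: 5 C4 ketone (1R,3aR,7aR)-1-[(2S)-1-{[tert-butyl(diphenyl)silyl]oxy}propan-2-yl]-7a-methyloctahydro-4H-inden-4-one
Conditions: n-Pr4NRuO4 (5 mol %), N-methylmorpholine N-oxide, 4 Å MS, CH2Cl2, rt
Reagents that add atoms: none
Why: Ley–Griffith oxidation of a secondary alcohol runs in a neutral medium, so the epimerisable trans ring fusion next to the new ketone and the silyl ether should both stay intact.

Step 4
Reactants: 5 C4 ketone; 6 dimethylzinc; 7 titanium tetrachloride
Product: 10 gem-dimethyl hydrindane tert-butyl(diphenyl){(2S)-2-[(1R,3aS,7aR)-4,4,7a-trimethyloctahydro-1H-inden-1-yl]propoxy}silane, via dichlorodimethyltitanium 8 (not isolated), via tertiary titanium alkoxide 9 (not isolated)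
Conditions: TiCl4 (3 equiv), Me2Zn (3 equiv), CH2Cl2, −40 °C; then 5, −40 → 0 °C
Reagents that add atoms: dimethylzinc (6), C[Zn]C
Why: Me2TiCl2 (8), formed from TiCl4 and Me2Zn, binds the C4 carbonyl oxygen and hands one methyl group to the face opposite the angular methyl group, giving the tertiary titanium alkoxide 9. The oxophilic, Lewis-acidic titanium then ionises the C4–O bond, and the tertiary cation, held as a tight ion pair, takes a second methyl group from titanium, so that C=O is exchanged for C(CH3)2 with loss of TiOCl2. The closest known reaction type is the direct geminal dimethylation of ketones with dichlorodimethyltitanium, together with the related methylation of tertiary alcohols and chlorides by methyltitanium chlorides. No ring is closed and no lasting stereocentre is made, because C4 carries two equal methyl groups in 10 and the centre present in 9 disappears again. The step needs substitution to outrun proton loss and a 1,2-hydride shift from C3a–H, which low temperature, an excess of methyl donor next to the cation and the non-basic medium (which also spares the trans ring fusion from epimerisation) should secure. The only other oxygen atom sits in a primary tert-butyldiphenylsilyl ether that is too hindered and too weakly basic to bind titanium or to ionise.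

Step 5
Reactants: 10 gem-dimethyl hydrindane
Product: 11 primary alcohol (2S)-2-[(1R,3aS,7aR)-4,4,7a-trimethyloctahydro-1H-inden-1-yl]propan-1-ol
Conditions: n-Bu4NF, THF, rt
Reagents that add atoms: none
Why: Fluoride-induced desilylation is driven by the strong silicon–fluorine bond, and the saturated hydrocarbon skeleton offers no other reactive site.

Step 6
Reactants: 11 primary alcohol
Product: 12 aldehyde (2S)-2-[(1R,3aS,7aR)-4,4,7a-trimethyloctahydro-1H-inden-1-yl]propanal
Conditions: n-Pr4NRuO4 (5 mol %), N-methylmorpholine N-oxide, 4 Å MS, CH2Cl2, rt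
Reagents that add atoms: none
Why: Ley–Griffith oxidation stops at the aldehyde under anhydrous conditions, and any epimerisation of the α-carbon is without consequence because that carbon becomes the ketone carbon in step 7.

Step 7
Reactants: 12 aldehyde
Product: 13 methyl ketone 1-[(1S,3aS,7aS)-4,4,7a-trimethyloctahydro-1H-inden-1-yl]ethan-1-one
Conditions: O2 (1 atm), Cu(OAc)2 (10 mol %), 2,2'-bipyridine (10 mol %), DABCO, DMF, 40 °C
Reagents that add atoms: dioxygen, O=O
Why: Copper-catalysed aerobic oxidative deformylation of an α-branched aldehyde (enolisation, oxygenation of the α-carbon, fragmentation to ketone and formic acid) is the established way from steroid 22-aldehydes to 20-ketones, and the acetyl group stays cis to the angular methyl group, which is also the thermodynamically preferred arrangement.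

Step 8
Reactants: 13 methyl ketone
Product: 15 enol triflate 1-[(1S,3aS,7aS)-4,4,7a-trimethyloctahydro-1H-inden-1-yl]ethenyl trifluoromethanesulfonate, via potassium enolate 14 (not isolated)
Conditions: KN(SiMe3)2, THF, −78 °C; PhNTf2, −78 → 0 °C
Reagents that add atoms: N-phenylbis(trifluoromethanesulfonimide), O=S(=O)(N(c1ccccc1)S(=O)(=O)C(F)(F)F)C(F)(F)F
Why: Kinetic deprotonation by a bulky amide base removes a methyl proton rather than the hindered ring C1–H, and O-sulfonylation of enolate 14 gives the terminal enol triflate without touching the C1 stereocentre.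

Step 9
Reactants: 16 dimethyl (R)-malate; 17 allyl bromide
Product: 19 dimethyl (2R,3S)-2-hydroxy-3-(prop-2-en-1-yl)butanedioate, via dilithium dianion 18 (not isolated)
Conditions: LiN(i-Pr)2 (2.2 equiv), THF, −78 → −20 °C; allyl bromide, −78 → −10 °C
Reagents that add atoms: allyl bromide (17), C=CCBr
Why: Fráter–Seebach alkylation, in which the alkoxide–enolate dianion 18 is held in a lithium chelate and the halide attacks the face anti to the ester-bearing substituent of the carbinol carbon, so the new centre is set anti to the hydroxyl group.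

Step 10
Reactants: 19 allylated malate
Product: 20 (2R,3S)-2-hydroxy-3-(prop-2-en-1-yl)butanedioic acid
Conditions: KOH, MeOH–H2O, rt; then aq HCl
Reagents that add atoms: potassium hydroxide, [K+].[OH-]
Why: Plain ester saponification, during which the α-carbon of the forming carboxylate is not acidic enough to epimerise.

Step 11
Reactants: 20 diacid
Product: 21 dioxolanone acid (2S)-2-[(4R)-2,2-dimethyl-5-oxo-1,3-dioxolan-4-yl]pent-4-enoic acid
Conditions: Me2C(OMe)2, p-TsOH (cat.), CH2Cl2, rt
Reagents that add atoms: 2,2-dimethoxypropane, COC(C)(C)OC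
Why: Acid-catalysed transketalisation closes the five-membered dioxolanone of the α-hydroxy acid in preference to the six-membered alternative, a known differentiation of 3-alkylmalic acids that masks the hydroxyl group and the future lactone carbonyl and leaves the other carboxyl group free.

Step 12
Reactants: 21 dioxolanone acid
Product: 24 (3R,4R)-3-hydroxy-4-(prop-2-en-1-yl)oxolan-2-one (hydroxyl and allyl groups cis), via mixed anhydride 22 (not isolated), via hydroxy dioxolanone 23 (not isolated)
Conditions: i-BuOCOCl, N-methylmorpholine, THF, −15 °C; NaBH4, THF–H2O, 0 °C; then 1 M HCl, rt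
Reagents that add atoms: none
Why: Mixed carbonic anhydride activation followed by borohydride reduction turns only the free carboxyl group into CH2OH and spares the alkene that borane would attack, and the new alcohol then attacks the activated dioxolanone carbonyl (5-exo-trig lactonisation) with loss of acetone and without involving a stereocentre.

Step 13
Reactants: 24 allyl hydroxy lactone
Product: 26 bicyclic lactol (3aR,6aR)-2-hydroxyhexahydrofuro[2,3-c]furan-6-one, via hydroxy aldehyde 25 (not isolated)
Conditions: O3, CH2Cl2, −78 °C; Me2S, −78 °C → rt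
Reagents that add atoms: ozone, [O-][O+]=O
Why: Ozonolysis with reductive work-up gives aldehyde 25, which the cis hydroxyl group traps as a five-membered hemiacetal, a closure open only to the cis isomer, so any trans material carried over from step 9 stays open-chain and separable.

Step 14
Reactants: 26 bicyclic lactol
Product: 28 bicyclic enol ether (3aR,6aR)-3a,6a-dihydrofuro[2,3-c]furan-6(4H)-one, via anomeric mesylate 27 (not isolated)
Conditions: MsCl, Et3N (excess), CH2Cl2, −40 °C → reflux
Reagents that add atoms: none
Why: Sulfonylation of the hemiacetal hydroxyl group and amine-induced elimination is the standard route from 2-deoxyfuranose hemiacetals to furanoid glycals, and the two ring-fusion centres cannot epimerise because a trans-fused bicyclo[3.3.0]octane would be far too strained.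

Step 15
Reactants: 28 bicyclic enol ether
Product: 29 iodoacetal (2S,3S,3aR,6aR)-3-iodo-2-methoxyhexahydrofuro[2,3-c]furan-6-one (iodine exo, methoxy trans to it)
Conditions: N-iodosuccinimide, MeOH–CH2Cl2, −20 → 0 °C, dark
Reagents that add atoms: N-iodosuccinimide, O=C1CCC(=O)N1I; methanol, CO
Why: Iodoalkoxylation of an enol ether, in which the iodonium ion forms on the convex face and methanol opens it at the oxygen-stabilised acetal carbon from the opposite side, both new centres being temporary.

Step 16
Reactants: 15 enol triflate; 29 iodoacetal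
Product: 30 coupled acetal (2S,3R,3aR,6aR)-2-methoxy-3-{1-[(1R,3aS,7aS)-4,4,7a-trimethyloctahydro-1H-inden-1-yl]ethenyl}hexahydrofuro[2,3-c]furan-6-one
Conditions: NiBr2(dme) (10 mol %), 4,4'-di-tert-butyl-2,2'-bipyridine (12 mol %), Mn powder (3 equiv), N,N-dimethylacetamide, rt → 40 °C
Reagents that add atoms: none
Why: Nickel-catalysed reductive cross-electrophile coupling of an alkenyl triflate with a secondary alkyl iodide, in which zerovalent nickel inserts into the C–O bond of 15, monovalent nickel abstracts iodine from 29, and the planar C3 radical is captured by the bulky alkenylnickel complex on the convex face of the cis-fused bicycle (anti to the lactone CH2 at C3a and to the endo methoxy group), which sets the (R)-configured CH centre before reductive elimination from trivalent nickel.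

Step 17
Reactants: 30 coupled acetal
Product: 31 lactol (3R,3aR,6aR)-2-hydroxy-3-{1-[(1R,3aS,7aS)-4,4,7a-trimethyloctahydro-1H-inden-1-yl]ethenyl}hexahydrofuro[2,3-c]furan-6-one
Conditions: 1 M HCl, THF, rt → 40 °C
Reagents that add atoms: water, O
Why: Acid-catalysed acetal hydrolysis, under which a γ-lactone is stable, the 1,1-disubstituted alkene is not protonated at this acidity, and the product rests in its closed hemiacetal form, which shields the allylic CH centre.

Step 18
Reactants: 31 lactol
Product: 32 diol (3R,4R)-3-hydroxy-4-{(2R)-1-hydroxy-3-[(1R,3aS,7aS)-4,4,7a-trimethyloctahydro-1H-inden-1-yl]but-3-en-2-yl}oxolan-2-one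
Conditions: NaBH(OAc)3, AcOH–MeCN, 0 °C → rt
Reagents that add atoms: none
Why: Chemoselective aldehyde reduction with a triacetoxyborohydride, which reduces the small equilibrium share of open hydroxy aldehyde but not the activated α-oxygenated lactone, while the acidic medium suppresses enolisation of the β,γ-unsaturated aldehyde and translactonisation.

Step 19
Reactants: 32 diol
Product: 33 target (2R)-2-[(3R,4R)-4-hydroxy-5-oxooxolan-3-yl]-3-[(1R,3aS,7aS)-4,4,7a-trimethyloctahydro-1H-inden-1-yl]but-3-en-1-yl acetate
Conditions: Ac2O (1.1 equiv), 2,4,6-collidine, CH2Cl2, −20 → 0 °C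
Reagents that add atoms: acetic anhydride, CC(=O)OC(C)=O
Why: Selective acylation of a primary alcohol, the competing secondary hydroxyl group being hindered and made less nucleophilic by the neighbouring lactone carbonyl.

**Compound list**
1 | vitamin D2 (ergocalciferol) | C[C@H](/C=C/[C@H](C)C(C)C)[C@H]1CC[C@@H]2[C@@]1(CCC/C2=C\C=C/3\C[C@H](CCC3=C)O)C | starting material
2 | keto aldehyde (2S)-2-[(1R,3aR,7aR)-7a-methyl-4-oxooctahydro-1H-inden-1-yl]propanal | C[C@H](C=O)[C@H]1CC[C@H]2C(=O)CCC[C@]12C | intermediate
3 | CD-ring diol (1R,3aR,4S,7aR)-1-[(2S)-1-hydroxypropan-2-yl]-7a-methyloctahydro-1H-inden-4-ol | C[C@H](CO)[C@H]1CC[C@H]2[C@@H](O)CCC[C@]12C | intermediate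
4 | primary tert-butyldiphenylsilyl ether of 3 | C[C@H](CO[Si](c1ccccc1)(c1ccccc1)C(C)(C)C)[C@H]1CC[C@H]2[C@@H](O)CCC[C@]12C | intermediate
5 | silyl-protected C4 ketone (1R,3aR,7aR) | C[C@H](CO[Si](c1ccccc1)(c1ccccc1)C(C)(C)C)[C@H]1CC[C@H]2C(=O)CCC[C@]12C | intermediate
6 | dimethylzinc | C[Zn]C | starting material
7 | titanium tetrachloride | Cl[Ti](Cl)(Cl)Cl | starting material
8 | dichlorodimethyltitanium | C[Ti](C)(Cl)Cl | intermediate
9 | tertiary titanium alkoxide (4-methyl, 4-O-TiCl2CH3 axial and cis to the 7a-methyl group) | C[C@H](CO[Si](c1ccccc1)(c1ccccc1)C(C)(C)C)[C@H]1CC[C@H]2[C@@](C)(O[Ti](C)(Cl)Cl)CCC[C@]12C | intermediate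
10 | silyl-protected 4,4,7a-trimethyl-trans-hydrindane (1R,3aS,7aR; side chain 2S) | C[C@H](CO[Si](c1ccccc1)(c1ccccc1)C(C)(C)C)[C@H]1CC[C@H]2C(C)(C)CCC[C@]12C | intermediate
11 | (2S)-2-[(1R,3aS,7aR)-4,4,7a-trimethyloctahydro-1H-inden-1-yl]propan-1-ol | C[C@H](CO)[C@H]1CC[C@H]2C(C)(C)CCC[C@]12C | intermediate
12 | (2S)-2-[(1R,3aS,7aR)-4,4,7a-trimethyloctahydro-1H-inden-1-yl]propanal | C[C@H](C=O)[C@H]1CC[C@H]2C(C)(C)CCC[C@]12C | intermediate
13 | 1-[(1S,3aS,7aS)-4,4,7a-trimethyloctahydro-1H-inden-1-yl]ethan-1-one | CC(=O)[C@H]1CC[C@H]2C(C)(C)CCC[C@]12C | intermediate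
14 | potassium enolate of 13 (terminal) | [K+].[O-]C(=C)[C@H]1CC[C@H]2C(C)(C)CCC[C@]12C | intermediate
15 | 1-[(1S,3aS,7aS)-4,4,7a-trimethyloctahydro-1H-inden-1-yl]ethenyl trifluoromethanesulfonate | C=C(OS(=O)(=O)C(F)(F)F)[C@H]1CC[C@H]2C(C)(C)CCC[C@]12C | intermediate
16 | dimethyl (R)-malate | COC(=O)C[C@@H](O)C(=O)OC | starting material
17 | allyl bromide | C=CCBr | starting material
18 | dilithium alkoxide–enolate of 16 (enolate oxygen cis to the carbinol carbon) | [Li+].[Li+].COC(=O)[C@H]([O-])/C=C(\[O-])OC | intermediate
19 | dimethyl (2R,3S)-2-hydroxy-3-(prop-2-en-1-yl)butanedioate | COC(=O)[C@H](O)[C@H](CC=C)C(=O)OC | intermediate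
20 | (2R,3S)-2-hydroxy-3-(prop-2-en-1-yl)butanedioic acid | OC(=O)[C@H](O)[C@H](CC=C)C(=O)O | intermediate
21 | (2S)-2-[(4R)-2,2-dimethyl-5-oxo-1,3-dioxolan-4-yl]pent-4-enoic acid | CC1(C)OC(=O)[C@H](O1)[C@H](CC=C)C(=O)O | intermediate
22 | isobutyl carbonic mixed anhydride of 21 | CC1(C)OC(=O)[C@H](O1)[C@H](CC=C)C(=O)OC(=O)OCC(C)C | intermediate
23 | (5R)-5-[(2R)-1-hydroxypent-4-en-2-yl]-2,2-dimethyl-1,3-dioxolan-4-one | CC1(C)OC(=O)[C@H](O1)[C@H](CC=C)CO | intermediate
24 | (3R,4R)-3-hydroxy-4-(prop-2-en-1-yl)oxolan-2-one (cis) | C=CC[C@@H]1COC(=O)[C@@H]1O | intermediate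
25 | 2-[(3R,4R)-4-hydroxy-5-oxooxolan-3-yl]acetaldehyde | O=CC[C@@H]1COC(=O)[C@@H]1O | intermediate
26 | (3aR,6aR)-2-hydroxyhexahydrofuro[2,3-c]furan-6-one (anomers) | OC1C[C@@H]2COC(=O)[C@@H]2O1 | intermediate
27 | anomeric mesylate of 26 | CS(=O)(=O)OC1C[C@@H]2COC(=O)[C@@H]2O1 | intermediate
28 | (3aR,6aR)-3a,6a-dihydrofuro[2,3-c]furan-6(4H)-one | C1=C[C@@H]2COC(=O)[C@@H]2O1 | intermediate
29 | (2S,3S,3aR,6aR)-3-iodo-2-methoxyhexahydrofuro[2,3-c]furan-6-one | CO[C@@H]1[C@@H](I)[C@@H]2COC(=O)[C@@H]2O1 | intermediate
30 | (2S,3R,3aR,6aR)-2-methoxy-3-{1-[(1R,3aS,7aS)-4,4,7a-trimethyloctahydro-1H-inden-1-yl]ethenyl}hexahydrofuro[2,3-c]furan-6-one | CO[C@@H]1[C@@H](C(=C)[C@H]3CC[C@H]4C(C)(C)CCC[C@]34C)[C@@H]2COC(=O)[C@@H]2O1 | intermediate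
31 | lactol corresponding to 30 (anomers) | OC1[C@@H](C(=C)[C@H]3CC[C@H]4C(C)(C)CCC[C@]34C)[C@@H]2COC(=O)[C@@H]2O1 | intermediate
32 | (3R,4R)-3-hydroxy-4-{(2R)-1-hydroxy-3-[(1R,3aS,7aS)-4,4,7a-trimethyloctahydro-1H-inden-1-yl]but-3-en-2-yl}oxolan-2-one | C=C([C@H]1CC[C@H]2C(C)(C)CCC[C@]12C)[C@H](CO)[C@@H]1COC(=O)[C@@H]1O | intermediate
33 | (2R)-2-[(3R,4R)-4-hydroxy-5-oxooxolan-3-yl]-3-[(1R,3aS,7aS)-4,4,7a-trimethyloctahydro-1H-inden-1-yl]but-3-en-1-yl acetate (CNP0252518.3) | C=C([C@H]1CC[C@H]2C(C)(C)CCC[C@]12C)[C@H](COC(C)=O)[C@@H]1COC(=O)[C@@H]1O | target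

**Step count**
Total step count: 19.
Longest linear sequence: 12 steps (steps 1–8 and 16–19, from vitamin D2). The malate branch has 7 steps before the union.

**Steps most likely to fail**

Step 4. The tertiary cation may lose a proton toward C3a or C5, or the C3a hydride may migrate, before the second methyl group arrives. Either path would divert material into alkenes and rearranged skeletons. Lewis-acid attack on the silyl ether is a lesser concern.
Fallback: the two methyl groups are built without any cation. Setting out from 5, non-basic Lombardo–Takai methylenation (Zn, CH2Br2, TiCl4, THF–CH2Cl2) should give the 4-methylidene hydrindane F1. Simmons–Smith cyclopropanation in the Furukawa variant (Et2Zn, CH2I2, CH2Cl2) should then give the spirocyclopropane F2. Hydrogenolysis of its unhindered CH2–CH2 bond (H2, 1 atm, PtO2, AcOH) comes back to the route at 10.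

Step 16. The iodide may be reduced at the metal surface with expulsion of the neighbouring alkoxy group (Boord-type elimination). Either partner may homocouple. Capture of the radical may be slow at the crowded alkenylnickel centre, or facial selectivity may erode.
Fallback: the alkenyl partner is made as a preformed nucleophile, so that no stoichiometric reductant meets the iodide. Setting out from 13, condensation with 2,4,6-triisopropylbenzenesulfonyl hydrazide should give the sulfonylhydrazone F3. A Shapiro reaction (n-BuLi, 2.2 equiv, THF, −78 → 0 °C) should give the alkenyllithium F4, and ZnCl2 the alkenylzinc chloride F5. A Negishi-type coupling of F5 with 29 (NiCl2(dme), 4,4'-di-tert-butyl-2,2'-bipyridine, THF–DMA) comes back to the route at 30, with the same convex-face control.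

Step 14. The activated hemiacetal may be substituted by chloride and resist elimination, or the acid-sensitive enol ether may hydrolyse or oligomerise in the presence of the ammonium salts.
Fallback: a neutral, thermal syn-elimination. Setting out from 26, PhSeH and BF3·OEt2 in CH2Cl2 should give the anomeric phenyl selenide F6. Oxidation (H2O2, THF, 0 °C) should give the selenoxide F7. Selenoxide elimination on warming with i-Pr2NEt comes back to the route at 28.

**Further compounds**
F1 | step 4 | tert-butyl(diphenyl){(2S)-2-[(1R,3aS,7aR)-7a-methyl-4-methylideneoctahydro-1H-inden-1-yl]propoxy}silane | C[C@H](CO[Si](c1ccccc1)(c1ccccc1)C(C)(C)C)[C@H]1CC[C@H]2C(=C)CCC[C@]12C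
F2 | step 4 | spiro[cyclopropane-1,4'-hydrindane] analogue of 10 | C[C@H](CO[Si](c1ccccc1)(c1ccccc1)C(C)(C)C)[C@H]1CC[C@H]2C3(CC3)CCC[C@]12C
F3 | step 16 | (E)-2,4,6-triisopropylbenzenesulfonylhydrazone of 13 | C/C(=N\NS(=O)(=O)c1c(C(C)C)cc(C(C)C)cc1C(C)C)[C@H]1CC[C@H]2C(C)(C)CCC[C@]12C
F4 | step 16 | 1-(4,4,7a-trimethylhydrindan-1-yl)ethenyllithium | [Li]C(=C)[C@H]1CC[C@H]2C(C)(C)CCC[C@]12C
F5 | step 16 | 1-(4,4,7a-trimethylhydrindan-1-yl)ethenylzinc chloride | Cl[Zn]C(=C)[C@H]1CC[C@H]2C(C)(C)CCC[C@]12C
F6 | step 14 | (3aR,6aR)-2-(phenylselanyl)hexahydrofuro[2,3-c]furan-6-one | c1ccccc1[Se]C1C[C@@H]2COC(=O)[C@@H]2O1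
F7 | step 14 | selenoxide of F6 | O=[Se](c1ccccc1)C1C[C@@H]2COC(=O)[C@@H]2O1
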